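**Retrosynthetic overview**

- Last bond: ring C4–CH2, made by a three-component reductive alkylation (Knoevenagel condensation, then transfer hydrogenation) between a dearomatised acylphloroglucinol and a cyclopentane β-hydroxy aldehyde.
- The hydroxy aldehyde comes from a cis-fused cyclopentane β-lactone by half-reduction.
- Key step: carbene-catalysed homoenolate annulation of 4-methylpenta-2,4-dienal with methyl vinyl ketone. The enal β-carbon, made nucleophilic, bonds to the enone β-carbon; aldol/lactonisation then closes the cyclopentane and sets its three stereocentres.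
- The dearomatised triketone comes from asymmetric dearomative prenylation of the 3-methyl acylphloroglucinol, itself from Friedel–Crafts acylation of 2-methylphloroglucinol.
- Ring order: the six-membered ring is bought as the arene and dearomatised (quaternary centre) in step 2; the cyclopentane (with a transient fused β-lactone) forms in step 4.

**Assumptions**

- (2R)-2-Methylbutanoic acid and 2-methylbenzene-1,3,5-triol are bought; descriptors of the ring quaternary carbon refer to the enol tautomer of the given SMILES.
- The enantiomer of the chiral ligand (step 2) that delivers the drawn configuration must be established on the first run. The sense of induction of the chiral carbene (step 4) is assigned by analogy and must be confirmed on the first run; the mirror-image precatalyst is used if it proves opposite.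
- Catalyst-bound species (carbene adducts, π-allyl palladium, aluminium alkoxides) are mechanistic intermediates and carry no number.

**Route**

Step 1
Reactants: 1 (2R)-2-methylbutanoic acid; 2 2-methylbenzene-1,3,5-triol (2-methylphloroglucinol)
Product: 4 (2R)-2-methyl-1-(2,4,6-trihydroxy-3-methylphenyl)butan-1-one, via (2R)-2-methylbutanoyl chloride 3 (not isolated)
Conditions: 1, (COCl)2 (1.05 equiv), DMF (cat.), CH2Cl2, 0 °C to rt; then 2, AlCl3 (3.5 equiv), PhNO2/CH2Cl2, 0 °C to rt; aq. HCl work-up
Reagents that add atoms: oxalyl chloride, O=C(Cl)C(=O)Cl (supplies the chlorine of 3; no atom of it remains in 4)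
Why: Friedel–Crafts C-acylation of the very electron-rich arene at one of its two equivalent free positions; the acylium ion is not enolised at or below room temperature, so the α-stereocentre of 1 is carried through and no new stereocentre forms.

Step 2
Reactants: 4 (2R)-2-methyl-1-(2,4,6-trihydroxy-3-methylphenyl)butan-1-one; 5 3-methylbut-2-en-1-yl acetate (prenyl acetate)
Product: 6 (6R)-3,5-dihydroxy-6-methyl-6-(3-methylbut-2-en-1-yl)-2-[(2R)-2-methylbutanoyl]cyclohexa-2,4-dien-1-one
Conditions: Pd2(dba)3·CHCl3 (2.5 mol%), trans-N,N'-bis[2-(diphenylphosphanyl)benzoyl]cyclohexane-1,2-diamine (Trost ligand, 7.5 mol%; enantiomer chosen for the 6R configuration), iPr2NEt (1.2 equiv), 5 (0.95 equiv), THF, 0 °C to rt; extract into aq. NaHCO3, acidify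
Reagents that add atoms: none
Why: Proposed new method: the zerovalent palladium catalyst ionises 5 to a π-prenyl complex of divalent palladium, and the phenolate of 4 attacks its unsubstituted terminus (linear prenyl) through the methyl-bearing ring carbon, the more electron-rich of the two open ring carbons as in the geminal dialkylations that give hop β-acids, while O-prenyl ethers are re-ionised by the catalyst and the chiral pocket of the ligand chooses the ring face to set the quaternary 6R centre; the closest known reaction types are the palladium-catalysed asymmetric allylic dearomatisation of phenols and naphthols and the Tsuji–Trost asymmetric prenylation of prochiral carbon nucleophiles.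

Step 3
Reactants: 7 2-methylprop-2-enal (methacrolein); 8 (triphenylphosphoranylidene)acetaldehyde
Product: 9 (2E)-4-methylpenta-2,4-dienal
Conditions: 7 (3 equiv), BHT (cat.), toluene, 70 °C, sealed vessel; filter through silica, distil
Reagents that add atoms: none
Why: Wittig olefination with a stabilised formyl ylide gives the E-enal and adds only once because dienal 9 is a poorer electrophile than 7; no stereocentre is formed.

Step 4
Reactants: 9 (2E)-4-methylpenta-2,4-dienal; 10 but-3-en-2-one (methyl vinyl ketone)
Product: 11 (1R,2S,5S)-5-methyl-2-(prop-1-en-2-yl)-6-oxabicyclo[3.2.0]heptan-7-one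
Conditions: (5aS,10bR)-2-mesityl-5a,10b-dihydro-4H,6H-indeno[2,1-b][1,2,4]triazolo[4,3-d][1,4]oxazin-2-ium chloride (10 mol%), DBU (12 mol%), 9 (1.5 equiv), 10 added over 6 h, ClCH2CH2Cl, 0 °C to rt
Reagents that add atoms: none
Why: Proposed new method: the chiral triazolylidene adds to the formyl group of 9 and turns its β-carbon into a nucleophile (a catalyst-bound homoenolate), which attacks the β-carbon of 10 so that two normally electrophilic carbons are joined (C2–C3 of 11) under catalyst facial control that fixes C2 as S; the azolium enolate left behind then adds to the methyl ketone (intramolecular aldol, acyl group trans to the neighbouring isopropenyl group) and the tertiary alkoxide acylates itself, which can only give the cis-fused β-lactone and frees the carbene, so all three stereocentres follow from the first bond and no co-product is formed; the closest known reaction type is the N-heterocyclic-carbene-catalysed homoenolate [3+2] annulation of enals with chalcones and 4-oxoenoates to cyclopentane-fused β-lactones, extended here to an unsubstituted vinyl ketone (added slowly to suppress oligomerisation and Stetter-type acyl-anion addition) and to a 2,4-dienal (β-attack expected over δ-attack because the six-membered Michael/oxy-Cope transition state reaches only the β-carbon).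

Step 5
Reactants: 11 (1R,2S,5S)-5-methyl-2-(prop-1-en-2-yl)-6-oxabicyclo[3.2.0]heptan-7-one
Product: 12 (1R,2S,5S)-2-hydroxy-2-methyl-5-(prop-1-en-2-yl)cyclopentane-1-carbaldehyde
Conditions: iBu2AlH (1.05 equiv), CH2Cl2, −78 °C; MeOH, then aq. KNaC4H4O6 (potassium sodium tartrate), 0 °C; used crude at once
Reagents that add atoms: none
Why: Half-reduction of a lactone: hydride adds once, the aluminium-bound tetrahedral intermediate is held at −78 °C until the quench and then opens to the β-hydroxy aldehyde; no bond to a stereocentre is broken, so the cis hydroxyl/formyl and trans isopropenyl relationships of 11 are kept.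

Step 6
Reactants: 6 (6R)-3,5-dihydroxy-6-methyl-6-(3-methylbut-2-en-1-yl)-2-[(2R)-2-methylbutanoyl]cyclohexa-2,4-dien-1-one; 12 (1R,2S,5S)-2-hydroxy-2-methyl-5-(prop-1-en-2-yl)cyclopentane-1-carbaldehyde
Product: 14 (6R)-3,5-dihydroxy-4-{[(1R,2S,5S)-2-hydroxy-2-methyl-5-(prop-1-en-2-yl)cyclopentyl]methyl}-6-methyl-6-(3-methylbut-2-en-1-yl)-2-[(2R)-2-methylbutanoyl]cyclohexa-2,4-dien-1-one (CNP0299585.1), via alkylidene triketone 13 (not isolated)
Conditions: 12 (1.2 equiv), diethyl 2,6-dimethyl-1,4-dihydropyridine-3,5-dicarboxylate (1.2 equiv), L-proline (10 mol%), CH2Cl2, rt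
Reagents that add atoms: none
Why: Three-component reductive alkylation (Knoevenagel condensation, then transfer hydrogenation): the only ring C–H of the vinylogous acid 6 condenses with aldehyde 12, and the strongly electrophilic alkylidene 13 takes hydride from the dihydropyridine at the exocyclic carbon; no new stereocentre forms, and the carbon next to the former formyl group already holds its thermodynamically preferred configuration (trans to both the isopropenyl and the ring methyl group), so all existing centres are retained.

**Compound list**

1 | (2R)-2-methylbutanoic acid | CC[C@@H](C)C(=O)O | starting material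
2 | 2-methylbenzene-1,3,5-triol | Cc1c(O)cc(O)cc1O | starting material
3 | (2R)-2-methylbutanoyl chloride | CC[C@@H](C)C(=O)Cl | intermediate
4 | (2R)-2-methyl-1-(2,4,6-trihydroxy-3-methylphenyl)butan-1-one | CC[C@@H](C)C(=O)c1c(O)cc(O)c(C)c1O | intermediate
5 | 3-methylbut-2-en-1-yl acetate | CC(C)=CCOC(C)=O | starting material
6 | (6R)-3,5-dihydroxy-6-methyl-6-(3-methylbut-2-en-1-yl)-2-[(2R)-2-methylbutanoyl]cyclohexa-2,4-dien-1-one | CC[C@@H](C)C(=O)C1=C(O)C=C(O)[C@@](C)(CC=C(C)C)C1=O | intermediate
7 | 2-methylprop-2-enal | C=C(C)C=O | starting material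
8 | (triphenylphosphoranylidene)acetaldehyde | O=CC=P(c1ccccc1)(c1ccccc1)c1ccccc1 | starting material
9 | (2E)-4-methylpenta-2,4-dienal | C=C(C)/C=C/C=O | intermediate
10 | but-3-en-2-one | C=CC(C)=O | starting material
11 | (1R,2S,5S)-5-methyl-2-(prop-1-en-2-yl)-6-oxabicyclo[3.2.0]heptan-7-one | C=C(C)[C@H]1CC[C@]2(C)OC(=O)[C@H]12 | intermediate
12 | (1R,2S,5S)-2-hydroxy-2-methyl-5-(prop-1-en-2-yl)cyclopentane-1-carbaldehyde | C=C(C)[C@H]1CC[C@](C)(O)[C@@H]1C=O | intermediate
13 | 5-hydroxy-6-{[(1R,2S,5S)-2-hydroxy-2-methyl-5-(prop-1-en-2-yl)cyclopentyl]methylidene}-2-methyl-2-(3-methylbut-2-en-1-yl)-4-[(2R)-2-methylbutanoyl]cyclohex-4-ene-1,3-dione (E/Z mixture; quaternary carbon as in 6) | C=C(C)[C@H]1CC[C@](C)(O)[C@@H]1C=C1C(=O)[C@@](C)(CC=C(C)C)C(=O)C(C(=O)[C@H](C)CC)=C1O | intermediate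
14 | (6R)-3,5-dihydroxy-4-{[(1R,2S,5S)-2-hydroxy-2-methyl-5-(prop-1-en-2-yl)cyclopentyl]methyl}-6-methyl-6-(3-methylbut-2-en-1-yl)-2-[(2R)-2-methylbutanoyl]cyclohexa-2,4-dien-1-one | C=C(C)[C@H]1CC[C@](C)(O)[C@@H]1CC1=C(O)[C@@](C)(CC=C(C)C)C(=O)C(C(=O)[C@H](C)CC)=C1O | target

**Step count and risks**

Total steps: 6. Longest linear sequence: 4 (steps 3, 4, 5, 6, from methacrolein); the other branch is steps 1, 2, 6.

Most likely to fail, first: step 4. Methyl vinyl ketone may oligomerise or take up the acyl-anion form of the catalyst adduct, the dienal may react at its δ-carbon, and the level and sense of induction are untested. The fallback sets out from none of the numbered compounds (9 and 10 are dropped) but from purchased chiral-pool material, and it comes back to the route at 11. (S)-(−)-Limonene F1 is ozonised at its ring alkene only (O3, CH2Cl2/MeOH, pyridine, −78 °C; Me2S) to (3S)-6-oxo-3-(prop-1-en-2-yl)heptanal F2. Oxidation with NaClO2/NaH2PO4/2-methylbut-2-ene gives (3S)-6-oxo-3-(prop-1-en-2-yl)heptanoic acid F3. Nucleophile-catalysed aldol-lactonisation (2-chloro-1-methylpyridinium iodide, 4-pyrrolidinopyridine, iPr2NEt, CH2Cl2) then closes the cis-fused β-lactone 11. Here the isopropenyl centre comes from limonene and the ring fusion is substrate-controlled.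

Second: step 2. Alkylation may go to the unsubstituted ring carbon or to oxygen, and face selection on a flat, nearly symmetric phenolate may be low. The fallback sets out from 4 and comes back at 14; it postpones the prenylation until the free ring position is blocked. Compound 4 is reductively alkylated with 12 (dihydropyridine, L-proline, as in step 6) to (2R)-1-(2,4,6-trihydroxy-3-{[(1R,2S,5S)-2-hydroxy-2-methyl-5-(prop-1-en-2-yl)cyclopentyl]methyl}-5-methylphenyl)-2-methylbutan-1-one F4. In F4 the methyl-bearing carbon is the only unhindered site for dearomatisation. Prenylation of F4 with 5 under the step 2 catalyst (using the ligand enantiomer that sets the 6R centre here), or with prenyl bromide/NaOMe, gives 14. If face selection is incomplete, the (6S)-epimer of the target F5 is removed by preparative HPLC.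

Third: step 5. The four-membered tetrahedral intermediate may collapse early and be reduced further, and 12 can dehydrate. The fallback sets out from 11 and comes back at 12. Full reduction with LiAlH4 (THF, 0 °C) gives the stable diol (1S,2S,3S)-2-(hydroxymethyl)-1-methyl-3-(prop-1-en-2-yl)cyclopentan-1-ol F6. Its primary alcohol alone is then oxidised (TEMPO cat., PhI(OAc)2, CH2Cl2, rt) to 12.

**Further compounds**

F1 | step 4 | (S)-(−)-limonene | CC1=CC[C@H](CC1)C(C)=C
F2 | step 4 | (3S)-6-oxo-3-(prop-1-en-2-yl)heptanal | O=CC[C@H](CCC(C)=O)C(C)=C
F3 | step 4 | (3S)-6-oxo-3-(prop-1-en-2-yl)heptanoic acid | OC(=O)C[C@H](CCC(C)=O)C(C)=C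
F4 | step 2 | (2R)-1-(2,4,6-trihydroxy-3-{[(1R,2S,5S)-2-hydroxy-2-methyl-5-(prop-1-en-2-yl)cyclopentyl]methyl}-5-methylphenyl)-2-methylbutan-1-one | C=C(C)[C@H]1CC[C@](C)(O)[C@@H]1Cc1c(O)c(C)c(O)c(C(=O)[C@H](C)CC)c1O
F5 | step 2 | (6S)-epimer of 14 at the ring quaternary carbon | C=C(C)[C@H]1CC[C@](C)(O)[C@@H]1CC1=C(O)[C@](C)(CC=C(C)C)C(=O)C(C(=O)[C@H](C)CC)=C1O
F6 | step 5 | (1S,2S,3S)-2-(hydroxymethyl)-1-methyl-3-(prop-1-en-2-yl)cyclopentan-1-ol | C=C(C)[C@H]1CC[C@](C)(O)[C@@H]1CO
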